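**Assumptions (one line):** The chiral auxiliary is taken to deliver the drawn series, the resolving amine is whichever enantiomer gives 6, and the Evans α-alkylation selectivity is transferred from the allylation case.

## Retrosynthetic overview
1. Integric acid comes from the C1 hydroxy-enone acid ester by Yamaguchi esterification with (2E,4S)-2,4-dimethyloct-2-enoic acid. The C7 enal comes from α′-vinylation of the enone with 2-bromopropene, then SeO2 oxidation. The C4 methyl ester is cleaved late.
2. The C1 hydroxy-enone comes from γ-hydroxylation of a bicyclic enone. Ring B of that enone closes by a Robinson-type aldol condensation of a 2-methyl-2-(3-oxobutyl)cyclohexanone, which sets C9=C10.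
3. **Key bond:** C5–C6, the quaternary centre, forms by photoredox decarboxylative Giese addition of the tertiary C5 radical (from the C5 carboxylic acid) to methyl vinyl ketone (MVK). The radical is attacked anti to the cis C4 ester and C10 acetate.
4. Ring A is a Diels–Alder adduct of 1-acetoxybutadiene and citraconic anhydride. Hydrogenation, regioselective methanolysis and resolution follow.
5. Ring order: ring A (Diels–Alder) first, then ring B (Giese, then aldol condensation).

## Route

**Step 1**
Reactants: 1 (E)-buta-1,3-dien-1-yl acetate; 2 citraconic anhydride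
Product: 3 (±)-cis-fused adduct, 4-acetoxy-3a-methyl-3a,4,7,7a-tetrahydro-2-benzofuran-1,3-dione (OAc endo, cis to both anhydride carbonyls; one enantiomer of the racemate drawn)
Conditions: toluene, BHT, 110 °C, sealed tube
Reagents that add atoms: none
Why: Diels–Alder reaction; the nucleophilic diene terminus bonds to the more electrophilic CH carbon of the anhydride, which puts C10(OAc) next to C5(Me), and endo, cis addition fixes C4, C5 and C10 relative to each other.

**Step 2**
Reactants: 3
Product: 4 (±)-4-acetoxy-3a-methylhexahydro-2-benzofuran-1,3-dione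
Conditions: H2 (1 atm), PtO2, EtOAc, 25 °C
Reagents that add atoms: none
Why: Heterogeneous hydrogenation of the disubstituted alkene; PtO2 avoids allylic-acetate hydrogenolysis and removes the allylic-radical/acyloxy-shift liability in step 5.

**Step 3**
Reactants: 4
Product: 5 (±)-2-acetoxy-6-(methoxycarbonyl)-1-methylcyclohexane-1-carboxylic acid (COOH, OAc and CO2Me all cis)
Conditions: MeOH, Et3N (0.1 equiv), 25→40 °C
Reagents that add atoms: methanol, CO
Why: Alcoholysis of the anhydride occurs at the less hindered carbonyl, next to C4–H, which leaves the acid on quaternary C5 as the radical precursor.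

**Step 4**
Reactants: 5
Product: 6 single enantiomer of 5 (SMILES as drawn)
Conditions: 1-phenylethylamine (1 equiv; enantiomer chosen to crystallise with 6), EtOAc/hexane, recrystallise the salt twice; then 1 M HCl, EtOAc
Reagents that add atoms: none
Why: Classical resolution through a diastereomeric ammonium salt fixes the absolute configuration, and every later stereocentre is set relative to C4/C5.

**Step 5**
Reactants: 6; 7 methyl vinyl ketone
Product: 8 methyl 3-acetoxy-2-methyl-2-(3-oxobutyl)cyclohexane-1-carboxylate (methyl cis to ester, oxobutyl trans to ester, OAc cis to ester)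
Conditions: [Ir{dF(CF3)ppy}2(dtbbpy)]PF6 (1 mol %), Cs2CO3 (1.1 equiv), MVK (5 equiv), DMF, blue LEDs, 25 °C
Reagents that add atoms: none
Why: Photoredox decarboxylative Giese reaction; the nucleophilic tertiary C5 radical adds, polarity-matched, to MVK from the face anti to the cis C4 ester and C10 acetate. This forms the quaternary centre with the chain trans to the C4 ester, so the methyl ends up cis to the ester as required.

**Step 6**
Reactants: 8
Product: 9 methyl 3-hydroxy-2-methyl-2-(3-oxobutyl)cyclohexane-1-carboxylate
Conditions: K2CO3, MeOH, 0→25 °C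
Reagents that add atoms: none
Why: Mild transesterification removes the acetate, and no stereocentre is changed.

**Step 7**
Reactants: 9
Product: 10 methyl 2-methyl-3-oxo-2-(3-oxobutyl)cyclohexane-1-carboxylate
Conditions: Dess–Martin periodinane, NaHCO3, CH2Cl2, 0→25 °C
Reagents that add atoms: none
Why: Oxidation of the secondary alcohol removes the C10 stereocentre and sets up the Robinson partner.

**Step 8**
Reactants: 10
Product: 11 methyl 8-oxo-11,12,13-trinoreremophil-9-en-15-oate (bicyclic enone; 5-Me; C9=C10–C8=O; C4-CO2Me cis to Me)
Conditions: NaOMe (0.3 equiv), MeOH, 65 °C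
Reagents that add atoms: none
Why: Intramolecular aldol condensation (Robinson closure) of the methyl-ketone enolate onto the C10 ketone, then E1cB dehydration, builds ring B; the basic medium lets C4 settle as the equatorial ester, which is cis to the axial 5-Me as in the target.

**Step 9**
Reactants: 11
Product: 12 methyl 1-hydroxy-8-oxo-11,12,13-trinoreremophil-9-en-15-oate (1-OH cis to 5-Me)
Conditions: KOtBu (2.5 equiv), tBuOH/THF 1:1, O2, 0 °C; then P(OEt)3, 25 °C
Reagents that add atoms: dioxygen, O=O
Why: γ-Hydroxylation through autoxidation of the extended dienolate, by analogy with 6β-hydroxylation of Δ4-3-keto steroids; axial attack syn to the axial Me gives the cis 1-OH, and P(OEt)3 reduces the hydroperoxide.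

**Step 10**
Reactants: 13 hexanoyl chloride
Product: 14 (S)-4-benzyl-3-hexanoyl-1,3-oxazolidin-2-one
Conditions: (S)-4-benzyl-1,3-oxazolidin-2-one, n-BuLi, THF, −78 °C; then 13
Reagents that add atoms: (S)-4-benzyl-1,3-oxazolidin-2-one (removable chiral auxiliary, recovered in step 12), O=C1N[C@@H](Cc2ccccc2)CO1
Why: N-Acylation of the lithiated oxazolidinone installs the removable chiral auxiliary.

**Step 11**
Reactants: 14
Product: 15 (S)-4-benzyl-3-[(S)-2-methylhexanoyl]oxazolidin-2-one
Conditions: NaHMDS, THF, −78 °C; then MeI (3 equiv), −78→−40 °C
Reagents that add atoms: iodomethane, CI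
Why: Evans alkylation of the Z-chelated enolate; MeI approaches anti to the benzyl group and gives the (S) centre (the descriptor is opposite to the allylation case because the two groups swap CIP priority).

**Step 12**
Reactants: 15
Product: 16 (S)-2-methylhexan-1-ol
Conditions: LiBH4 (2 equiv), H2O (1 equiv), Et2O, 0 °C
Reagents that add atoms: none
Why: Reductive removal of the auxiliary (recovered as the oxazolidinone), with no stereocentre touched.

**Step 13**
Reactants: 16
Product: 17 (S)-2-methylhexanal
Conditions: DMP, CH2Cl2, 25 °C, 1 h
Reagents that add atoms: none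
Why: Mild oxidation, chosen to limit α-epimerisation.

**Step 14**
Reactants: 17
Product: 18 ethyl (2E,4S)-2,4-dimethyloct-2-enoate
Conditions: triethyl 2-phosphonopropionate, LiCl, DBU, MeCN, 0→25 °C
Reagents that add atoms: triethyl 2-phosphonopropionate, CCOC(=O)C(C)P(=O)(OCC)OCC
Why: Masamune–Roush Horner–Wadsworth–Emmons olefination gives the E trisubstituted enoate, and the α-stereocentre is preserved under the mild base.

**Step 15**
Reactants: 18
Product: 19 (2E,4S)-2,4-dimethyloct-2-enoic acid
Conditions: LiOH, THF/MeOH/H2O, 50 °C; then 1 M HCl
Reagents that add atoms: lithium hydroxide, [Li+].[OH-]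
Why: Saponification of the hindered enoate.

**Step 16**
Reactants: 12; 19
Product: 20 C1 ester, methyl 1-[(2E,4S)-2,4-dimethyloct-2-enoyloxy]-8-oxo-11,12,13-trinoreremophil-9-en-15-oate
Conditions: 2,4,6-Cl3C6H2COCl, Et3N, THF, 25 °C (forms the mixed anhydride of 19); then 12, DMAP, toluene, 60 °C
Reagents that add atoms: none
Why: Yamaguchi esterification of the hindered allylic alcohol with retention at C1.

**Step 17**
Reactants: 20; 21 2-bromopropene
Product: 22 methyl 7-isopropenyl analogue of 20 (7-substituent trans to 5-Me)
Conditions: Pd2(dba)3 (3 mol %), XPhos (9 mol %), LiHMDS (2.2 equiv), 21 (3 equiv), THF, 60 °C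
Reagents that add atoms: none
Why: Proposed new method: the kinetic α′-enolate at C7 (more acidic than the C4 ester α-H) transmetalates to Pd(II)–isopropenyl formed by oxidative addition, and reductive elimination forms C7–C11; the closest known reaction is Buchwald–Hartwig α-vinylation of ketones, and C7 epimerises to the equatorial trans isomer under the basic conditions.

**Step 18**
Reactants: 22
Product: 23 the free C4 carboxylic acid
Conditions: Me3SnOH (10 equiv), 1,2-dichloroethane, 80 °C
Reagents that add atoms: trimethyltin hydroxide, C[Sn](C)(C)O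
Why: Selective cleavage of the methyl ester leaves the hindered allylic C1 ester, enone and alkenes intact.

**Step 19**
Reactants: 23
Product: 24 integric acid
Conditions: SeO2 (2 equiv), 1,4-dioxane, 100 °C, 4 h
Reagents that add atoms: selenium dioxide, O=[Se]=O
Why: Riley allylic oxidation of the isopropenyl methyl gives the α-methylene aldehyde without touching any stereocentre.

## Compound list
1 | (E)-buta-1,3-dien-1-yl acetate | CC(=O)O/C=C/C=C | starting material
2 | citraconic anhydride | CC1=CC(=O)OC1=O | starting material
3 | (±) Diels–Alder adduct (one enantiomer of the racemate drawn) | CC(=O)O[C@@H]1C=CC[C@@H]2C(=O)OC(=O)[C@]12C | intermediate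
4 | (±) hydrogenated anhydride (one enantiomer drawn) | CC(=O)O[C@@H]1CCC[C@@H]2C(=O)OC(=O)[C@]12C | intermediate
5 | (±) half-ester acid (one enantiomer drawn) | CC(=O)O[C@@H]1CCC[C@H](C(=O)OC)[C@]1(C)C(=O)O | intermediate
6 | resolved half-ester acid | CC(=O)O[C@@H]1CCC[C@H](C(=O)OC)[C@]1(C)C(=O)O | intermediate
7 | methyl vinyl ketone | C=CC(C)=O | starting material
8 | Giese product | CC(=O)O[C@@H]1CCC[C@H](C(=O)OC)[C@@]1(C)CCC(C)=O | intermediate
9 | hydroxy ketone | O[C@@H]1CCC[C@H](C(=O)OC)[C@@]1(C)CCC(C)=O | intermediate
10 | diketone | O=C1CCC[C@H](C(=O)OC)[C@@]1(C)CCC(C)=O | intermediate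
11 | bicyclic enone | C1C[C@@]2(C)C(=CC1=O)CCC[C@@H]2C(=O)OC | intermediate
12 | 1-hydroxy enone | C1C[C@@]2(C)C(=CC1=O)[C@H](O)CC[C@@H]2C(=O)OC | intermediate
13 | hexanoyl chloride | CCCCCC(=O)Cl | starting material
14 | N-hexanoyl imide | CCCCCC(=O)N1[C@@H](Cc2ccccc2)COC1=O | intermediate
15 | (S)-2-methylhexanoyl imide | CCCC[C@H](C)C(=O)N1[C@@H](Cc2ccccc2)COC1=O | intermediate
16 | (S)-2-methylhexan-1-ol | OC[C@@H](C)CCCC | intermediate
17 | (S)-2-methylhexanal | O=C[C@@H](C)CCCC | intermediate
18 | ethyl (2E,4S)-2,4-dimethyloct-2-enoate | CCOC(=O)/C(C)=C/[C@@H](C)CCCC | intermediate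
19 | (2E,4S)-2,4-dimethyloct-2-enoic acid | OC(=O)/C(C)=C/[C@@H](C)CCCC | intermediate
20 | C1 ester of 12 | C1C[C@@]2(C)C(=CC1=O)[C@H](OC(=O)/C(C)=C/[C@@H](C)CCCC)CC[C@@H]2C(=O)OC | intermediate
21 | 2-bromopropene | C=C(C)Br | starting material
22 | 7-isopropenyl methyl ester | C=C(C)[C@@H]1C[C@@]2(C)C(=CC1=O)[C@H](OC(=O)/C(C)=C/[C@@H](C)CCCC)CC[C@@H]2C(=O)OC | intermediate
23 | free acid (isopropenyl) | C=C(C)[C@@H]1C[C@@]2(C)C(=CC1=O)[C@H](OC(=O)/C(C)=C/[C@@H](C)CCCC)CC[C@@H]2C(=O)O | intermediate
24 | integric acid | C=C(C=O)[C@@H]1C[C@@]2(C)C(=CC1=O)[C@H](OC(=O)/C(C)=C/[C@@H](C)CCCC)CC[C@@H]2C(=O)O | target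

## Totals
Total steps: 19. Longest linear sequence: 13 (steps 1–9, then 16–19).

## Three steps most likely to fail
1. **Step 5 (Giese at the congested tertiary radical).** Reduction or MVK oligomerisation may compete with addition, and facial selectivity is not guaranteed. Fallback (different approach): a proline-catalysed Hajos–Parrish/Wieland–Miescher-type Robinson annulation on 2-methylcyclohexane-1,3-dione (from cyclohexane-1,3-dione and MeI). Then homologate the saturated C4 ketone (methoxymethylene Wittig, hydrolysis, Pinnick) and continue with the γ-hydroxylation.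
2. **Step 9 (γ-hydroxylation).** Regio- and stereoselectivity are uncertain, because the C7 α′-site competes and the 1-OH could form trans to Me. Fallback (different approach): omit the hydrogenation in step 2, so the Δ1,2 alkene survives. After deacetylation, do a C10-hydroxyl-directed VO(acac)2/TBHP epoxidation of the allylic alkene, then a base-induced epoxide-to-allylic-alcohol isomerisation that places the cis C1–OH. Protect C1–OH as its TBS ether, hydrogenate the remaining alkene, then oxidise C10 and close ring B.
3. **Step 17 (α′-vinylation of the enone).** Competing enolisation at the C4 ester, a sluggish Pd cycle and Pd(0) ionisation of the allylic C1 ester are the concerns. Fallback (different approach): C7 aldol with acetone, dehydration to the isopropylidene enone, then kinetic deconjugative protonation to the isopropenyl ketone.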